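The data were generated by integration on assumed constants, noise included.

I decide what to do with the eta flask at 80 min by counting J before I think about rates. Eta is the flask asked about, and theta is the earlier run with less Z.

in all of them: D 12 mM; G 4.9 mol%

| flask | Z | J | remark | time |
|---|---|---|---|---|
| eta | 1 equiv | 1.3 equiv | the very flask that is asked about, followed so far |  |
| theta | 0.50 equiv | 1.3 equiv | run made earlier |  |
| flask | 1.00 equiv | 1.30 equiv |  | 80 min |

| run | time / min | E / % |
|---|---|---|
| eta | 5.00 | 55.8 |
| eta | 8.00 | 59.7 |
| eta | 12.0 | 60.2 |
| eta | 20.0 | 60.5 |
| eta | 30.0 | 60.3 |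
| eta | 40.0 | 61.0 |
| eta | 60.0 | 60.3 |
| theta | 0.333 | 15.9 |
| theta | 0.833 | 31.2 |
| theta | 1.50 | 47.2 |
| theta | 2.50 | 62.9 |
| theta | 3.00 | 68.3 |
| theta | 4.00 | 76.2 |
| theta | 6.00 | 82.7 |

(each reading ± 0.3 percentage points)

* E, in percent of the D first charged, at 80 min
* what to do for the largest gain in E; "none" if nothing gains more than 2 percentage points (south / west / north / east / none)
* E present, with what was taken out counted in, in percent of the D first charged, after south
* E present, with what was taken out counted in, in percent of the D first charged, after north

- south: at 80 min take out 90% of the E then present, then wait 25 min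
- west: at 80 min add G, 50.0% of the amount charged, then wait 25 min
- north: change nothing and wait 25 min more
- east: at 80 min add J, 100% of the amount charged, then wait 25 min

- what is taken out of E is counted as made
- steps that have been proposed: D + G <-> X; J + X -> G + E; Z + G <-> Q; J + Q -> G + L
- additions bring no volume worth counting

The bench rule says that a charge of 1.30 equiv on D is an excess, so D should finish and E should approach full yield. The eta readings break that rule: E reads 60.2% at 12.0 min and 60.3% at 60.0 min. The proposed steps show the border. G binds D as X and Z as Q, and J spends itself on either form, so each E or L costs one J. I therefore use the J cover, the J charged divided by the D and Z charged that can consume it: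

cover = c(J) / (c(D) + c(Z)) = 15.6 mM / 24.0 mM = 0.650

In eta the cover stands below one, so J is the limiting reagent and the bench rule fails. Theta has a cover of 0.867 and reads 82.7% at 6.00 min, higher than the eta plateau at the same G loading.

So I expect eta to stay on its plateau. South, west and north add no J, so I expect no gain from them. East adds J against what the first charge leaves unpaid:

cover after east = 15.6 mM / 8.40 mM = 1.86

That is above one, so east should finish the flask.

The forecast gives 60.4% now, 60.4% after south, 60.4% after north, and east as the best move: “East restarts the reaction”.

The eta flask gives 60.7% at 80 min, 60.7% after south and 60.7% after north. The best move is east, which gains 39 percentage points.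

    D + G ⇌ X (K = 210 M⁻¹, k = 36.9 M⁻¹ s⁻¹)
    J + X → G + E (k = 163 M⁻¹ s⁻¹)
    Z + G ⇌ Q (K = 22000 M⁻¹, k = 41.7 M⁻¹ s⁻¹)
    J + Q → G + L (k = 8.95 M⁻¹ s⁻¹)

In eta, a cover of 0.650 ends with J at 0% of its charge, and the cover of 1.86 after east goes with that gain. The neighbour with 5.20 equiv of J has a cover of 2.60, above one, so the reckoned share of J left over is 61.5%. At 80 min that neighbour holds D at 0%, Z at 0% and E at 100%, with J at 62% of its charge.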